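The earlier runs and the new flask are calculated for an exercise, and the scatter is random.

83% of the substrate charged stood as target at 4.00 min of the theta run, after 90% at 3.00 min, so target is first made and then lost.

| flask | substrate | gas phase | remark | time |
|---|---|---|---|---|
| theta | 0.0066 M | 2 mM (held) | run made earlier |  |
| south-east | 0.0060 M | 2.0 mM (held) |  | 12 min |
| north-east | 0.015 M | 2.0 mM (held) |  | 12 min |
| south | 0.050 M | 2.0 mM (held) |  | 12 min |
| north-west | 0.15 M | 2.0 mM (held) |  | 12 min |
| west | 0.50 M | 2.0 mM (held) |  | 12 min |

- theta (time / min: target / %): 0.667: 45; 1.33: 73; 2.00: 83; 3.00: 90; 4.00: 83

(scatter of a reading: 2 percentage points)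

- at the start none of the gas phase is in solution
- "hardly changes" means that all values lie within two and a half points (for a concentration: within two and a half percent of the largest)

- amount of target at the end, in percent of the substrate charged for south-east, north-east, south, north-west, west, in this order
- the course of these numbers from the first flask to the last (falls all the way / falls, then rises / hardly changes / rises, then falls / rises all the way)

Two constants can be read from the theta run. Early on, the target reading stands for reacted substrate, so the reading at 1.33 min gives substrate a first-order making constant of 0.984 min⁻¹, a mean lifetime of 1.02 min. The spread of birth times is then replaced by that mean: target at 4.00 min has aged 2.98 min, which gives a loss constant of 0.0624 min⁻¹. The quantity to carry is the selectivity factor σ, the loss constant over the making constant, 0.0634. If both steps take dissolved gas at first order, the gas cancels in σ, and target depends on a, the fraction of substrate left, as (a^σ − a)/(1 − σ).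

Two extreme flasks follow. With gas at saturation throughout, substrate keeps the mean lifetime 1.02 min and target ages for the rest of the time, which gives 50.4% for south-east at 12 min. The exact curve for steady gas gives 50.5%, so the mean costs little. With gas far below saturation, the reaction slows but target follows the same curve in a, and a flask that stops with a above 0.0526, the peak of that curve, stops on its rising side. My own reckoning puts the row near 50.4% at first, then higher, then lower at the last flask, with no number of my own for that last flask.

The forecast gives 50%, 51%, 56%, 75% and 45%, course rises, then falls, on the ground that “At 0.5 M, gas delivered limits conversion to about 45%”.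

The flasks give 53.7%, 55.3%, 61.2%, 77.9% and 57.9%, course rises, then falls.

    substrate + dissolved gas → target (k = 11.0 M⁻¹ s⁻¹)
    dissolved gas + target → over-reacted product (k = 0.250 M⁻¹ s⁻¹)
    gas phase ⇌ dissolved gas, rate k3*(csat - [dissolved gas]) (kL = 0.223 s⁻¹)
    dissolved gas + target → over-reaction product (k = 0.228 M⁻¹ s⁻¹)

In south-east at 0.880 min, substrate has a half-life of 0.60 min by its step, shorter than the 29 min of target by the step to over-reaction product, and target is made 16.3 times faster than it is used up; that flask ends at 53.7% against the reckoned 50.4%. With σ, the 40.8% of substrate left in west at 12.0 min gives 57.3% on the curve, and that flask holds 57.9%. The 19.3% left in north-west at 6.00 min gives 75.6%, and that flask holds 77.2%.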